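**Target analysis.** Huazhongilexin is the all-trans, C2-symmetric (2S,3R,4R,5S)-2,5-bis(4-hydroxy-3,5-dimethoxyphenyl)-3,4-bis(hydroxymethyl)tetrahydrofuran (lignan numbering 7S,8R,7'S,8'R).

## Retrosynthetic overview

1. Target ⇒ removal of the benzyl (phenol) and TBDPS (CH2OH) groups ⇒ THF C7–O–C7' bond by SN1 cyclodehydration of a C2-symmetric 1,4-diaryl-butane-1,4-diol.
2. Diol ⇒ LiAlH4 opening of a C2-symmetric cis-fused bis-γ-lactone, then selective silylation of the two primary alcohols.
3. Dilactone ⇒ proposed new catalytic asymmetric double Mukaiyama aldol/bis-lactonisation of 2,5-bis(trimethylsilyloxy)furan (from succinic anhydride) with two O-benzylsyringaldehydes; this makes both C7–C8 bonds and fixes C8/C8'.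
4. Ring order: two temporary γ-lactone rings (step 3) → opened (step 4) → the tetrahydrofuran ring (step 6).

Assumption: simple reagents (BnBr, TMSCl, TBDPSCl) are listed under "Reagents that add atoms" and not numbered; the catalyst enantiomer that gives the (1S,2S,5S,6S)-dilactone is the one used.

## Route

**Step 1**
Reactants: 1, syringaldehyde (4-hydroxy-3,5-dimethoxybenzaldehyde)
Product: 2, 4-(benzyloxy)-3,5-dimethoxybenzaldehyde
Conditions: BnBr (1.2 equiv), K2CO3, DMF, 60 °C
Reagents that add atoms: benzyl bromide, BrCc1ccccc1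
Why: Williamson O-alkylation of the phenoxide; no stereocentre is involved.

**Step 2**
Reactants: 3, succinic anhydride
Product: 4, 2,5-bis(trimethylsilyloxy)furan
Conditions: TMSCl (2.5 equiv), Et3N (3 equiv), ZnCl2 (cat.), MeCN, rt → 45 °C; filter, distil
Reagents that add atoms: chlorotrimethylsilane, C[Si](C)(C)Cl
Why: Double O-silylation of the anhydride by soft enolisation gives the aromatic bis(silyl ketene acetal), a known preparation; no stereocentre.

**Step 3 (proposed new step)**
Reactants: 2, 4-(benzyloxy)-3,5-dimethoxybenzaldehyde (2.1 equiv); 4, 2,5-bis(trimethylsilyloxy)furan (1.0 equiv)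
Product: 5, (1S,2S,5S,6S)-2,6-bis[4-(benzyloxy)-3,5-dimethoxyphenyl]-3,7-dioxabicyclo[3.3.0]octane-4,8-dione (cis-fused dilactone, both aryl groups exo)
Conditions: 3,3'-bis[3,5-bis(trifluoromethyl)phenyl]-1,1'-binaphthyl-2,2'-disulfonimide (5 mol %; enantiomer chosen for (1S,2S,5S,6S)-5), Et2O, −78 → −40 °C; then TFA (5 equiv), CH2Cl2, 0 °C → rt; recrystallise to upgrade ee
Reagents that add atoms: none
Why: Proposed new method: a catalytic enantioselective double Mukaiyama aldol/bis-lactonisation in which 4 serves as a 1,2-bis-nucleophile. The disulfonimide is silylated by 4 to a Me3Si+/chiral-anion pair that activates 2 as an O-silyl oxocarbenium; C3 of 4 attacks it (first C–C bond, sets C8 under catalyst control) and silyl transfer regenerates the catalyst. The resulting 5-silyloxyfuran-2(3H)-one is still a silyl ketene acetal and attacks a second activated aldehyde at C4 anti to the new C3 substituent (substrate and catalyst control matched), giving the trans, C2-symmetric bis-adduct (not isolated). TFA removes the TMS ethers and each benzylic OH lactonises onto the distal carbonyl, which only the trans bis-adduct can do, giving the cis-fused exo,exo dilactone; C7/C7' are expected to follow the sense of the racemic reaction and one of them is re-formed under SN1 control in step 6. Closest known reactions: the stoichiometric TiCl4-mediated racemic double aldol of 2,5-bis(trimethylsilyloxy)furan with aryl aldehydes to lignan dilactones, and disulfonimide/IDPi "silylium" asymmetric Mukaiyama aldols of simple silyl ketene acetals with aromatic aldehydes.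

**Step 4**
Reactants: 5, dilactone
Product: 6, (1S,2R,3R,4S)-1,4-bis[4-(benzyloxy)-3,5-dimethoxyphenyl]-2,3-bis(hydroxymethyl)butane-1,4-diol
Conditions: LiAlH4 (4 equiv), THF, 0 °C → rt; Fieser work-up
Reagents that add atoms: none
Why: Hydride reduction of both γ-lactones cleaves only the acyl C–O bonds, so all four stereocentres are retained (the S → R change at C2/C3 is a CIP priority change only), and the cis-fused bicycle cannot epimerise α to carbonyl before reduction.

**Step 5**
Reactants: 6, tetraol
Product: 7, (1S,2R,3R,4S)-1,4-bis[4-(benzyloxy)-3,5-dimethoxyphenyl]-2,3-bis[(tert-butyldiphenylsilyloxy)methyl]butane-1,4-diol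
Conditions: TBDPSCl (2.2 equiv), imidazole, CH2Cl2–DMF, 0 °C
Reagents that add atoms: tert-butyl(chloro)diphenylsilane, CC(C)(C)[Si](Cl)(c1ccccc1)c1ccccc1
Why: Chemoselective silylation: the bulky silyl chloride reacts with the two primary alcohols and leaves the hindered secondary benzylic alcohols free, blocking the competing furofuran closure.

**Step 6**
Reactants: 7, bis-TBDPS diol
Product: 8, (2S,3R,4R,5S)-2,5-bis[4-(benzyloxy)-3,5-dimethoxyphenyl]-3,4-bis[(tert-butyldiphenylsilyloxy)methyl]tetrahydrofuran (all-trans)
Conditions: BF3·OEt2 (0.5 equiv), CH2Cl2, −40 → 0 °C; Et3N quench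
Reagents that add atoms: none
Why: SN1 cycloetherification: BF3 ionises one benzylic alcohol to a 4-alkoxybenzyl cation that is captured by the other benzylic OH (five-membered ring); the nucleophilic carbinol keeps its configuration, the new C–O bond forms trans to the adjacent CH2OTBDPS group, and reversible ionisation funnels any epimer to the all-trans thermodynamic isomer.

**Step 7**
Reactants: 8, protected tetrahydrofuran
Product: 9, [(2S,3R,4R,5S)-2,5-bis[4-(benzyloxy)-3,5-dimethoxyphenyl]tetrahydrofuran-3,4-diyl]dimethanol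
Conditions: TBAF (3 equiv), THF, rt
Reagents that add atoms: none
Why: Fluoride-mediated desilylation of the primary TBDPS ethers; benzyl ethers, the THF ring and the stereocentres are inert to these conditions.

**Step 8**
Reactants: 9, di-O-benzyl diol
Product: 10, Huazhongilexin
Conditions: H2 (1 atm), 10 % Pd/C, EtOAc–MeOH, rt, stopped at full conversion
Reagents that add atoms: none
Why: Hydrogenolysis of the aryl benzyl ethers is much faster than cleavage of the dialkyl benzylic C–O bonds of the THF ring, and no stereocentre is touched.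

## Compound list

1 | syringaldehyde (4-hydroxy-3,5-dimethoxybenzaldehyde) | COc1cc(C=O)cc(OC)c1O | starting material
2 | 4-(benzyloxy)-3,5-dimethoxybenzaldehyde | COc1cc(C=O)cc(OC)c1OCc1ccccc1 | intermediate
3 | succinic anhydride | O=C1CCC(=O)O1 | starting material
4 | 2,5-bis(trimethylsilyloxy)furan | C[Si](C)(C)Oc1ccc(O[Si](C)(C)C)o1 | intermediate
5 | (1S,2S,5S,6S)-2,6-bis[4-(benzyloxy)-3,5-dimethoxyphenyl]-3,7-dioxabicyclo[3.3.0]octane-4,8-dione | COc1cc(cc(OC)c1OCc1ccccc1)[C@H]1OC(=O)[C@H]2[C@@H]1C(=O)O[C@@H]2c1cc(OC)c(OCc2ccccc2)c(OC)c1 | intermediate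
6 | (1S,2R,3R,4S)-1,4-bis[4-(benzyloxy)-3,5-dimethoxyphenyl]-2,3-bis(hydroxymethyl)butane-1,4-diol | COc1cc(cc(OC)c1OCc1ccccc1)[C@@H](O)[C@@H](CO)[C@H](CO)[C@H](O)c1cc(OC)c(OCc2ccccc2)c(OC)c1 | intermediate
7 | (1S,2R,3R,4S)-1,4-bis[4-(benzyloxy)-3,5-dimethoxyphenyl]-2,3-bis[(tert-butyldiphenylsilyloxy)methyl]butane-1,4-diol | COc1cc(cc(OC)c1OCc1ccccc1)[C@@H](O)[C@@H](CO[Si](c1ccccc1)(c1ccccc1)C(C)(C)C)[C@H](CO[Si](c1ccccc1)(c1ccccc1)C(C)(C)C)[C@H](O)c1cc(OC)c(OCc2ccccc2)c(OC)c1 | intermediate
8 | (2S,3R,4R,5S)-2,5-bis[4-(benzyloxy)-3,5-dimethoxyphenyl]-3,4-bis[(tert-butyldiphenylsilyloxy)methyl]tetrahydrofuran | COc1cc(cc(OC)c1OCc1ccccc1)[C@H]1O[C@H](c2cc(OC)c(OCc3ccccc3)c(OC)c2)[C@@H](CO[Si](c2ccccc2)(c2ccccc2)C(C)(C)C)[C@@H]1CO[Si](c1ccccc1)(c1ccccc1)C(C)(C)C | intermediate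
9 | [(2S,3R,4R,5S)-2,5-bis[4-(benzyloxy)-3,5-dimethoxyphenyl]tetrahydrofuran-3,4-diyl]dimethanol | COc1cc(cc(OC)c1OCc1ccccc1)[C@H]1O[C@H](c2cc(OC)c(OCc3ccccc3)c(OC)c2)[C@@H](CO)[C@@H]1CO | intermediate
10 | Huazhongilexin, 4,4'-[(2S,3R,4R,5S)-3,4-bis(hydroxymethyl)tetrahydrofuran-2,5-diyl]bis(2,6-dimethoxyphenol) | COc1cc([C@H]2O[C@H](c3cc(OC)c(O)c(OC)c3)[C@@H](CO)[C@@H]2CO)cc(OC)c1O | target

## Summary

Total steps: 8. Longest linear sequence: 7 (steps 1, 3, 4, 5, 6, 7, 8 from syringaldehyde); step 2 is a one-step side branch.

Steps most likely to fail: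

1. **Step 3 (proposed new asymmetric double aldol).** Risks are low enantio- or diastereocontrol in the first aldol and a sluggish second aldol of the acyloxy ketene acetal. Fallback (known chemistry): make racemic 5 by the stoichiometric TiCl4-mediated double aldol of 4 with 2, resolve by preparative chiral SFC, and rejoin at step 4.
2. **Step 6 (SN1 cycloetherification).** The benzylic cation can instead be trapped by the electron-rich second arene to give an aryltetralin, or the closure may give incomplete trans selectivity. Fallback: switch to a base-mediated quinone-methide closure. Carry the phenols as TIPS ethers from step 1, acetylate the two benzylic alcohols of the diol, and treat with TBAF/H2O at 0 °C; fluoride-triggered 1,6-elimination gives the bis-p-quinone methide, which is hydrated and closes by oxa-1,6-addition with no carbocation involved.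
3. **Step 8 (hydrogenolysis).** Over-reduction could cleave the benzylic C–O bonds of the THF ring. Fallback: change the protecting-group strategy by using allyl bromide in step 1, and remove the allyl ethers at the end with Pd(PPh3)4/K2CO3/MeOH so that no H2/Pd is applied to the ring.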